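## Analysis of the target

The target is 8-(3,4-dimethoxyphenyl)-2,6-dimethoxynaphthalene-1,4-dione. Quinone ring A carries carbonyls at C1 and C4, a methoxy group on C2 and a hydrogen on C3. It is fused through C4a and C8a to benzene ring B, which has H at C5, OMe at C6, H at C7 and the 3,4-dimethoxyphenyl group at C8.

There is no stereocentre. The aryl group has no ortho substituent of its own, so the C8–aryl axis is not a stable stereo-element, and any stereocentre in an intermediate needs no control.

The sensitive part is the 2-methoxyquinone. It is a vinylogous ester and a Michael acceptor, so nucleophiles can displace the C2 methoxy by addition–elimination and reductants give the hydroquinone. It is therefore unveiled last. The four aryl methyl ethers are robust.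

Two regiochemical problems make the synthesis hard. Ring B is 1,2,3,5-tetrasubstituted, with the aryl group at C8 peri to the C1 carbonyl, a hindered site for a biaryl coupling. In ring A the methoxy must sit on C2, next to the carbonyl that faces the aryl group, and not on C3.

The strategy rests on the six carbons of ring B falling into three two-carbon units: C8/C8a, C4a/C5 and C6/C7. Each is an alkyne, and the first two are tethered through C1–C2–C3–C4. The aryl group and the C6 methoxy then arrive as alkyne substituents, and the C1 carbonyl and C2 methoxy are fixed by the tether. Only C4 must be oxygenated afterwards.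

## Retrosynthetic reasoning

**18 to 17.** The C4=O bond is cut first, leading back to 1-naphthol 17. The quinone is the most fragile function, so it is made last. The C1 hydroxyl of 17 directs a phenol-to-para-quinone oxidation to the free C4 position, and C2 already bears its methoxy, so the 2-methoxy-1,4-quinone should arise without an isomer problem.

**17 to 15.** The C3–C4 unsaturation is removed, giving tetralone 15. A dehydrogenation in the forward sense passes through dienone 16, which tautomerises to 17. The racemic C2 centre of 15 is erased here, which is why it is never controlled.

**15 to 11 and 14.** Three bonds of ring B are cut together: C4a–C8a, C5–C6 and C7–C8. This gives the 1,7-diyne 11 (aryl ynone at one end, terminal alkyne at the other) and the ynol ether 14. Cutting here places every ring B substituent on an alkyne carbon, so no aromatic substitution and no hindered biaryl coupling is needed. The forward reaction is a metal-catalysed [2+2+2] cyclotrimerisation. It must pair 11 with 14 rather than with a second molecule of 11, and it must put the methoxy carbon at C6, meta to the aryl group.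

**14 to 12.** The C≡C bond of 14 is traced to the acetal 12 by twofold β-elimination with a strong amide base. The acetylide 13 is the resting form until protonation.

**11 to 10.** The terminal C–H of 11 is traced to a C–Si bond in 10. The silyl group keeps the alkyl alkyne inert while carbanions are used earlier, and it is removed under neutral conditions that spare the ynone.

**10 to 6 and 7.** The acyl–alkynyl bond (C1–C8a of the target) is cut. Acetylide 8, made from arylalkyne 7, adds to the N-methoxy-N-methylamide 6, and the chelated adduct 9 stops the addition at the ketone stage.

**6 to 5, then 5 to 3 and 2, then 2 to 1.** Amide 6 comes from ester 5. The C2–C3 bond of the later ring A is cut in 5, giving enolate 4 of ester 3 and the primary triflate 2, which is made from alcohol 1. The methoxy-bearing carbon thus comes from a two-carbon ester that already holds the oxygen.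

## Alternatives that were turned down

**Alternative 1: vinylquinone as diene.**
- Disconnection: C4a–C5 and C6–C7 of ring B. The diene is quinone A1, using its C4a=C8a ring double bond and the exocyclic 1-arylvinyl group. The two-carbon partner is ketene acetal A2.
- Forward key step: a [4+2] addition followed by double enolisation gives hydroquinone A3. β-Elimination of one acetal methoxy then aromatises ring B, and oxidation of the hydroquinone gives the target.
- For: ring A has its final oxygenation pattern and oxidation level from the start, so no late dehydrogenation is needed. The regiochemistry has an electronic basis: the C2 methoxy makes C4=O a vinylogous ester, so C1=O activates C4a for attack by the nucleophilic CH2 of A2.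
- Against: A1 is a 2-vinylquinone, at once a diene and a dienophile, and such compounds dimerise and polymerise readily. Electron-rich ketene acetals also add to quinones stepwise, and the dipolar intermediate can close through oxygen to benzofuran-type products or give [2+2] adducts instead of the carbocycle. A1 must be made by building a 1,1-diarylethene and oxidising to the quinone just before use.
- Comparison: the step count is similar, and this route is stronger on redox economy. The chosen route offers a stable, purifiable key precursor 11 and a key step whose side reactions are limited to alkyne oligomerisation.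

**Alternative 2: aryne [2+2], then ring expansion.**
- Disconnection: C1–C8a and C4–C4a, with ring A grown from a four-membered ring.
- Forward key step: fluoride releases the 3-aryl-5-methoxybenzyne from silylaryl triflate A4, and A2 adds in a [2+2] cycloaddition to give benzocyclobutenone acetal A5. Hydrolysis gives benzocyclobutenone A6. A two-carbon unit carrying the methoxy group is then added to its carbonyl, thermal 4π ring opening and 6π closure expand the ring, and oxidation follows.
- For: aryne–ketene acetal cycloadditions are mild and dependable, ring B stays aromatic throughout, and benzocyclobutenone ring expansions are predictable. Taken alone, this key step is probably more certain than a cyclotrimerisation.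
- Against: A4 is a 1,2,3,5-tetrasubstituted arene with adjacent silyl and triflate groups next to the aryl group, so it needs a long regiocontrolled arene synthesis including a biaryl coupling. The 3-aryl group biases the aryne only by size, not inductively, so the regioisomeric [2+2] adduct is a real risk. After the key step C2 and C3 are still missing and C4 is a CH2 that must be oxidised.
- Comparison: this route is clearly longer. The chosen route sets the whole ring B pattern and closes both rings in one step.

**Alternative 3: Claisen closure onto an aryl glyoxylate.**
- Disconnection: C2–C3 of ring A.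
- Forward key step: base converts the acetyl methyl group of keto ester A7 into an enolate that attacks the ester carbonyl of the neighbouring glyoxylate. This closes ring A as hydroxyquinone A8, and O-methylation of the C2 hydroxyl finishes the synthesis.
- For: the closure is intramolecular and driven by formation of the acidic hydroxyquinone anion. Ring A appears directly at the right oxidation level, and no oxidation follows. On certainty of ring closure and on redox economy this alternative is stronger than the chosen route.
- Against: the difficulty lies in A7, a 1,2,3,5-tetrasubstituted benzene with two adjacent acyl groups and the glyoxylate between the acetyl and aryl groups. Electrophilic acylation would go ortho or para to the methoxy group, not to that position. A7 therefore needs directed metalation or halogen–metal exchange with a masked acetyl group, plus a hindered biaryl coupling. The enolate can also add reversibly to the ketone carbonyl of the glyoxylate in a five-membered aldol, and methylation of A8 can give the 4-methoxy-1,2-quinone isomer.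
- Comparison: the chosen route offers in exchange a short, convergent path to its key precursor from four simple building blocks, with no aromatic substitution and no biaryl coupling.

Key step: step 7

Remark on the chemistry: the target has no stereocentre. Compounds 5, 6, 10, 11 and 15 carry one stereocentre at the methoxy-bearing carbon and are made and used as racemates, and 9 as a diastereomer mixture, because this centre becomes sp2 in step 8.

## Route

Step 1
Reactants: 1 4-(trimethylsilyl)but-3-yn-1-ol
Product: 2 4-(trimethylsilyl)but-3-yn-1-yl trifluoromethanesulfonate
Conditions: Tf2O, 2,6-lutidine, CH2Cl2, −78 °C; used at once without purification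
Reagents that add atoms: trifluoromethanesulfonic anhydride, O=S(=O)(OS(=O)(=O)C(F)(F)F)C(F)(F)F
Why: O-sulfonylation of a primary alcohol; the hindered pyridine base takes up the acid without being N-alkylated by the product, and the silylalkyne is inert.

Step 2
Reactants: 3 methyl methoxyacetate; 2 4-(trimethylsilyl)but-3-yn-1-yl trifluoromethanesulfonate
Product: 5 methyl 2-methoxy-6-(trimethylsilyl)hex-5-ynoate (racemic), via lithium enolate 4 (not isolated)
Conditions: LiN(iPr)2 (LDA, commercial solution), THF, −78 °C; then 2, −78 → −30 °C (3 and base in slight excess over 2)
Reagents that add atoms: none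
Why: Ester enolate alkylation (SN2); the primary triflate should react at low temperature, where E2 elimination and Claisen self-condensation of 4 are slow, and an excess of enolate limits dialkylation. The new stereocentre forms without control, which is acceptable because it is erased later.

Step 3
Reactants: 5 methyl 2-methoxy-6-(trimethylsilyl)hex-5-ynoate
Product: 6 N,2-dimethoxy-N-methyl-6-(trimethylsilyl)hex-5-ynamide (racemic)
Conditions: MeNH(OMe)·HCl, iPrMgCl, THF, −20 → 0 °C
Reagents that add atoms: N,O-dimethylhydroxylamine hydrochloride, CNOC.Cl
Why: Direct aminolysis of a methyl ester by the chloromagnesium amide formed in the flask (Weinreb amide formation); the silylalkyne tolerates the Grignard reagent.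

Step 4
Reactants: 7 4-ethynyl-1,2-dimethoxybenzene; 6 N,2-dimethoxy-N-methyl-6-(trimethylsilyl)hex-5-ynamide
Product: 10 1-(3,4-dimethoxyphenyl)-4-methoxy-8-(trimethylsilyl)octa-1,7-diyn-3-one (racemic), via lithium arylethynide 8 (not isolated), via lithium hemiaminal adduct 9 (not isolated)
Conditions: n-BuLi, THF, −78 °C; then 6, −78 → 0 °C; poured into cold 1 M HCl
Reagents that add atoms: none
Why: Weinreb ketone synthesis; the chelated tetrahedral adduct 9 survives until work-up, so a second addition to the ynone cannot occur. The inverse acidic quench protonates the released amine before it can add to the ynone.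

Step 5
Reactants: 10 1-(3,4-dimethoxyphenyl)-4-methoxy-8-(trimethylsilyl)octa-1,7-diyn-3-one
Product: 11 1-(3,4-dimethoxyphenyl)-4-methoxyocta-1,7-diyn-3-one (racemic)
Conditions: AgNO3 (0.1 equiv), acetone/H2O, rt, dark
Reagents that add atoms: none
Why: Silver-catalysed protodesilylation of an alkynylsilane; silver activates the C–Si bond towards water, and the alkynylsilver species is protonated in the medium. Near-neutral conditions avoid the conjugate addition to the ynone that methoxide or unbuffered fluoride would risk.

Step 6
Reactants: 12 chloroacetaldehyde dimethyl acetal (2-chloro-1,1-dimethoxyethane)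
Product: 14 methoxyethyne, via sodium methoxyethynide 13 (not isolated)
Conditions: NaNH2 (3 equiv), liq. NH3, −33 °C; NH3 evaporated; sat. aq. NaCl, −20 °C; distilled into a −78 °C trap and kept as a cold solution in ClCH2CH2Cl
Reagents that add atoms: none
Why: Twofold β-elimination (loss of methanol, then of HCl) with sodium amide gives the ynol ether, held as its acetylide 13 until cold brine protonates it. The volatile product is handled only in cold solution and used promptly.

Step 7
Reactants: 11 1-(3,4-dimethoxyphenyl)-4-methoxyocta-1,7-diyn-3-one; 14 methoxyethyne
Product: 15 8-(3,4-dimethoxyphenyl)-2,6-dimethoxy-3,4-dihydronaphthalen-1(2H)-one (racemic)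
Conditions: Cp*RuCl(cod) (5–10 mol%), 14 (3 equiv), ClCH2CH2Cl, 0 °C → rt, slow addition of 11, closed vessel
Reagents that add atoms: none
Why: Ruthenium-catalysed [2+2+2] alkyne cyclotrimerisation of an α,ω-diyne with a monoalkyne; the closest known cases are Cp*RuCl(cod)-catalysed cycloadditions of 1,6-diynes and of 1,7-diynones with terminal alkynes. Loss of cod lets the divalent ruthenium fragment Cp*RuCl bind both alkynes of 11, and oxidative cyclisation joins C4a to C8a in a ruthenacyclopentadiene of tetravalent ruthenium; this closes six-membered ring A by metal-templated coupling of the two alkynes held together by the four-atom tether C1–C4. Alkyne 14 then inserts at the unhindered Ru–C5 bond, forming C5–C6, and C–C reductive elimination forms C7–C8, closing ring B as a benzene and returning divalent ruthenium. No stereocentre is created, and the racemic C2 centre is a spectator. The step needs cross-selectivity: slow addition of 11 into an excess of 14 keeps the diyne dilute, so the terminal alkyne of a second molecule of 11 should rarely intercept the metallacycle. It also needs regioselectivity, with the methoxy carbon at C6 and not C7: the bulky aryl group on C8 should make the metallacycle take the substituted alkyne carbon next to C5–H and the CH carbon next to C8, the meta orientation usual for unsymmetrical diynes under this catalyst. Polarity should point the same way, since the nucleophilic CH carbon of the ynol ether is paired with C8, the β-carbon of the ynone.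

Step 8
Reactants: 15 8-(3,4-dimethoxyphenyl)-2,6-dimethoxy-3,4-dihydronaphthalen-1(2H)-one
Product: 17 8-(3,4-dimethoxyphenyl)-2,6-dimethoxynaphthalen-1-ol, via 4H-naphthalenone 16 (not isolated)
Conditions: DDQ (1.05 equiv), 1,4-dioxane, 80 °C, N2
Reagents that add atoms: none
Why: Quinone dehydrogenation of a tetralone; DDQ abstracts hydride from C3 of the enol form of the α-methoxy ketone, loss of a proton gives dienone 16, and tautomerisation should deliver the aromatic naphthol. About one equivalent of oxidant under anhydrous conditions is used to limit further oxidation; the C2 stereocentre disappears here.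

Step 9
Reactants: 17 8-(3,4-dimethoxyphenyl)-2,6-dimethoxynaphthalen-1-ol
Product: 18 8-(3,4-dimethoxyphenyl)-2,6-dimethoxynaphthalene-1,4-dione (target)
Conditions: (KSO3)2NO (2.5 equiv), KH2PO4, H2O/acetone, 0 °C → rt
Reagents that add atoms: potassium nitrosodisulfonate (Fremy's salt), [K+].[K+].[O]N(S(=O)(=O)[O-])S(=O)(=O)[O-]
Why: Teuber oxidation of a phenol with a free para position; one radical equivalent removes the phenolic hydrogen, a second couples through oxygen at C4, and loss of imidodisulfonate gives the 1,4-quinone. The C2 methoxy blocks the ortho position, so the para-quinone should be the only product, and the buffered medium spares the methoxyquinone.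

## Compound list

1 | 4-(trimethylsilyl)but-3-yn-1-ol | C[Si](C)(C)C#CCCO | starting material
2 | 4-(trimethylsilyl)but-3-yn-1-yl trifluoromethanesulfonate | C[Si](C)(C)C#CCCOS(=O)(=O)C(F)(F)F | intermediate
3 | methyl methoxyacetate | COCC(=O)OC | starting material
4 | lithium 1,2-dimethoxyethen-1-olate (enolate of 3) | [Li+].[O-]C(OC)=COC | intermediate (not isolated)
5 | methyl 2-methoxy-6-(trimethylsilyl)hex-5-ynoate (racemic) | COC(=O)C(OC)CCC#C[Si](C)(C)C | intermediate
6 | N,2-dimethoxy-N-methyl-6-(trimethylsilyl)hex-5-ynamide (racemic) | CON(C)C(=O)C(OC)CCC#C[Si](C)(C)C | intermediate
7 | 4-ethynyl-1,2-dimethoxybenzene | C#Cc1ccc(OC)c(OC)c1 | starting material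
8 | lithium (3,4-dimethoxyphenyl)ethynide | [Li+].[C-]#Cc1ccc(OC)c(OC)c1 | intermediate (not isolated)
9 | lithium 1-(3,4-dimethoxyphenyl)-4-methoxy-3-[methoxy(methyl)amino]-8-(trimethylsilyl)octa-1,7-diyn-3-olate (diastereomer mixture) | [Li+].[O-]C(C#Cc1ccc(OC)c(OC)c1)(N(C)OC)C(OC)CCC#C[Si](C)(C)C | intermediate (not isolated)
10 | 1-(3,4-dimethoxyphenyl)-4-methoxy-8-(trimethylsilyl)octa-1,7-diyn-3-one (racemic) | COc1ccc(C#CC(=O)C(OC)CCC#C[Si](C)(C)C)cc1OC | intermediate
11 | 1-(3,4-dimethoxyphenyl)-4-methoxyocta-1,7-diyn-3-one (racemic) | C#CCCC(OC)C(=O)C#Cc1ccc(OC)c(OC)c1 | intermediate
12 | chloroacetaldehyde dimethyl acetal (2-chloro-1,1-dimethoxyethane) | COC(CCl)OC | starting material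
13 | sodium methoxyethynide | [Na+].[C-]#COC | intermediate (not isolated)
14 | methoxyethyne | COC#C | intermediate
15 | 8-(3,4-dimethoxyphenyl)-2,6-dimethoxy-3,4-dihydronaphthalen-1(2H)-one (racemic) | COC1CCc2cc(OC)cc(-c3ccc(OC)c(OC)c3)c2C1=O | intermediate
16 | 8-(3,4-dimethoxyphenyl)-2,6-dimethoxynaphthalen-1(4H)-one | COC1=CCc2cc(OC)cc(-c3ccc(OC)c(OC)c3)c2C1=O | intermediate (not isolated)
17 | 8-(3,4-dimethoxyphenyl)-2,6-dimethoxynaphthalen-1-ol | COc1ccc2cc(OC)cc(-c3ccc(OC)c(OC)c3)c2c1O | intermediate
18 | 8-(3,4-dimethoxyphenyl)-2,6-dimethoxynaphthalene-1,4-dione | COC1=CC(=O)c2cc(OC)cc(-c3ccc(OC)c(OC)c3)c2C1=O | target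

## Step count and least certain steps

Total: 9 steps. Longest linear sequence: 8 steps (steps 1–5 and 7–9, from 1); step 6 is a one-step branch.

**Step 7 (key step).** Three things may go wrong. Regiocontrol in the uptake of 14 may be poor, because the strong polarisation of the ynol ether could compete with the steric bias and place the methoxy group at C7. Alkyne 14 may oligomerise, or 11 may self-couple through its terminal alkyne. Metallacycle formation from a 1,7-diyne with one internal terminus may be slow. The fallback changes the monoalkyne and the way the C6 oxygen is introduced, and it also makes 14 and step 6 unnecessary. It sets out from 11. Cyclotrimerisation with ethynylboronic acid pinacol ester (C#CB1OC(C)(C)C(C)(C)O1) under Cp*RuCl(cod), a known route to arylboronates in which the bulky boronate goes meta, should give 8-(3,4-dimethoxyphenyl)-2-methoxy-6-(4,4,5,5-tetramethyl-1,3,2-dioxaborolan-2-yl)-3,4-dihydronaphthalen-1(2H)-one F1. Oxidation of the C–B bond with NaBO3·4H2O in THF/H2O should give 8-(3,4-dimethoxyphenyl)-6-hydroxy-2-methoxy-3,4-dihydronaphthalen-1(2H)-one F2. O-methylation with MeI and K2CO3 in acetone returns to the route at 15.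

**Step 8.** The electron-rich naphthol 17 is more easily oxidised than the enol of 15, so over-oxidation or oxidative coupling of the product by DDQ may compete, and enolisation of 15 may be slow. The fallback removes the free oxidant. It sets out from 15. Enolisation with LiN(SiMe3)2 and trapping with Me3SiCl should give {[8-(3,4-dimethoxyphenyl)-2,6-dimethoxy-3,4-dihydronaphthalen-1-yl]oxy}trimethylsilane F3. Pd(OAc)2 (1 equiv) in MeCN (Saegusa–Ito dehydrogenation: palladium enolate at C2, β-hydride elimination from C3) should give 16, which tautomerises, returning to the route at 17.

**Step 5.** Water may add to the ynone, by conjugate addition or silver-promoted hydration, during desilylation, or catalyst turnover may stall. The fallback changes the order of events. It sets out from 6. Desilylation with K2CO3 in MeOH, harmless at the amide stage, should give N,2-dimethoxy-N-methylhex-5-ynamide F4. Addition of 8 in excess (the aryl acetylide is the less basic one, so the alkyl alkyne stays largely protonated), followed by the same inverse acidic quench, returns to the route at 11.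

**Step 2.** The lithium enolate may cause E2 elimination of the homopropargylic triflate, self-condensation of the ester, or dialkylation. The fallback uses a stabilised, non-basic carbon nucleophile. It sets out from 2. Alkylation of the sodium salt of dimethyl 2-methoxymalonate (NaH, THF/DMF) should give dimethyl 2-methoxy-2-[4-(trimethylsilyl)but-3-yn-1-yl]propanedioate F5. Krapcho dealkoxycarbonylation (LiCl, wet DMSO, 140 °C) returns to the route at 5.

## Further compounds

F1 | step 7 | 8-(3,4-dimethoxyphenyl)-2-methoxy-6-(4,4,5,5-tetramethyl-1,3,2-dioxaborolan-2-yl)-3,4-dihydronaphthalen-1(2H)-one (racemic) | COC1CCc2cc(B3OC(C)(C)C(C)(C)O3)cc(-c3ccc(OC)c(OC)c3)c2C1=O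
F2 | step 7 | 8-(3,4-dimethoxyphenyl)-6-hydroxy-2-methoxy-3,4-dihydronaphthalen-1(2H)-one (racemic) | COC1CCc2cc(O)cc(-c3ccc(OC)c(OC)c3)c2C1=O
F3 | step 8 | {[8-(3,4-dimethoxyphenyl)-2,6-dimethoxy-3,4-dihydronaphthalen-1-yl]oxy}trimethylsilane | COC1=C(O[Si](C)(C)C)c2c(-c3ccc(OC)c(OC)c3)cc(OC)cc2CC1
F4 | step 5 | N,2-dimethoxy-N-methylhex-5-ynamide (racemic) | C#CCCC(OC)C(=O)N(C)OC
F5 | step 2 | dimethyl 2-methoxy-2-[4-(trimethylsilyl)but-3-yn-1-yl]propanedioate | COC(=O)C(OC)(CCC#C[Si](C)(C)C)C(=O)OC
A1 | alternative 1 | 2-[1-(3,4-dimethoxyphenyl)ethenyl]-6-methoxycyclohexa-2,5-diene-1,4-dione | C=C(c1ccc(OC)c(OC)c1)C1=CC(=O)C=C(OC)C1=O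
A2 | alternative 1 | 1,1-dimethoxyethene | C=C(OC)OC
A3 | alternative 1 | 8-(3,4-dimethoxyphenyl)-2,6,6-trimethoxy-5,6-dihydronaphthalene-1,4-diol | COc1cc(O)c2c(c1O)C(c1ccc(OC)c(OC)c1)=CC(OC)(OC)C2
A4 | alternative 2 | 2-(3,4-dimethoxyphenyl)-4-methoxy-6-(trimethylsilyl)phenyl trifluoromethanesulfonate | COc1cc(-c2ccc(OC)c(OC)c2)c(OS(=O)(=O)C(F)(F)F)c([Si](C)(C)C)c1
A5 | alternative 2 | 5-(3,4-dimethoxyphenyl)-3,7,7-trimethoxybicyclo[4.2.0]octa-1,3,5-triene | COc1cc2c(c(-c3ccc(OC)c(OC)c3)c1)C(OC)(OC)C2
A6 | alternative 2 | 5-(3,4-dimethoxyphenyl)-3-methoxybicyclo[4.2.0]octa-1,3,5-trien-7-one | COc1cc2c(c(-c3ccc(OC)c(OC)c3)c1)C(=O)C2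
A7 | alternative 3 | methyl 2-[2-acetyl-6-(3,4-dimethoxyphenyl)-4-methoxyphenyl]-2-oxoacetate | COC(=O)C(=O)c1c(C(C)=O)cc(OC)cc1-c1ccc(OC)c(OC)c1
A8 | alternative 3 | 8-(3,4-dimethoxyphenyl)-2-hydroxy-6-methoxynaphthalene-1,4-dione | OC1=CC(=O)c2cc(OC)cc(-c3ccc(OC)c(OC)c3)c2C1=O
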